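## Analysis of the target

CNP0142137.1 (37) is a germacrane-type sesquiterpene lactone. With germacrane numbers, C1–C10 form the ten-membered carbocycle, C11–C13 are the branch on C7 (C12 lactone carbonyl, C13 acetoxymethyl), and the methyl groups sit on C4 and C10. An ether oxygen bridges C1 and C4, so O–C1–C2–C3–C4 is a 2,5-cis-tetrahydrofuran inside the carbocycle. C6–C7 is fused to a butenolide (O–C6, C12=O, C7=C11) whose γ-carbon C6 carries the exocyclic enol-lactone alkene C5=C6 (E, that is, C4 and C7 cis within the ring). The ring stereocentres are C1 (S), C4 (R), C8 (S) and C10 (R); the 2-methyloxirane-2-carboxylate on O8 adds one (S) centre. C1 and C4 are tied cis by the bridge, the C10 hydroxyl and the ring oxygen on C1 stand as after syn addition to a Z alkene, and the C8 acyloxy group is 1,3-syn to the C10 hydroxyl. Sensitive groups are the ylidene butenolide (electrophilic, base-labile), the allylic acetate on the butenolide α-carbon (a latent leaving group), the epoxy ester and the free tertiary alcohol. The difficulty lies in the strained, oxygen-bridged ten-membered ring, in stereocentres on both sides of the bridge, and in telling apart the oxygens on C5, C8, C10 and C13 late in the route. The strategy rests on one feature: a 2,5-cis-tetrahydrofuran with an oxygen on each flanking carbon (C10–OH, and one oxidation level back an oxygen on C5). This is the pattern left by oxidative cyclisation of a 1,5-diene C4=C5 / C1=C10 in which C6 is an ester carbon.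

## Retrosynthetic reasoning

**C5=C6 (37 ⇒ 36 ⇒ 35).** The enol-lactone alkene is disconnected first, to a C5 sulfonate (36) on the saturated lactone 35. It is the most fragile unit, so it is made last. Its geometry can be left to the ring only once the ring exists: in the bridged ring C4 and C7 can only be cis across C5=C6, whereas an open-chain elimination would turn C4 away from C7. The C5 oxygen costs nothing, because it is the second hydroxyl delivered by the key step. The forward step must be a mild E1cB elimination that spares acetate, epoxide and tertiary alcohol.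

**Acyl groups (35 ⇒ 34 ⇒ 33 ⇒ 29 + 31).** The O13–acetyl and O8–acyl bonds are cut. The C8 ester is placed while C5 and C13 are still silylated, so C8–OH is the only free secondary hydroxyl; the acetate follows once C13–OH is the only primary one. The forward esterification must join a hindered allylic alcohol to an α-quaternary epoxy acid (as salt 31, from ester 30) without touching the tertiary C10–OH.

**C8 configuration (29 ⇒ 28 ⇒ 27 ⇒ 26).** The C8–H bond is cut back to ketone 27. The ring closure is not trusted to set C8. Instead both C8 epimers of 26 are oxidised to 27, and the free C10 hydroxyl directs a 1,3-syn reduction through borinate 28, which matches the syn relationship in 37.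

**C7–C8 (26 ⇒ 25).** The carbocycle is opened between the bromine-bearing sp2 carbon C7 and the carbinol carbon C8. Every other ring bond either lies next to a centre made in the key step or belongs to the butenolide. The forward step is an intramolecular Nozaki–Hiyama–Kishi coupling, helped by the cis-tetrahydrofuran, which holds both arms on one face.

**C6–C7 and O6–C12 (23 ⇒ 22 ⇒ 21 + 15; 21 ⇐ 20).** The butenolide is split into aldehyde 15 and dibromoacrylate 20, which supplies C7, C11, C12 and C13 and keeps a second bromine on C7 for the ring closure. The coupling must be at C6 and not at C8, because the new alkoxide closes onto the ester and the lactone has to be the 6,12 one. The forward step must metalate only the bromine cis to the ester (carbenoid 21) and lactonise (alkoxide 22).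

**C7 unit (20 ⇒ 19 ⇒ 18 ⇒ 17 ⇒ 16).** C7=C11 comes from dibromo-olefination of keto ester 19, whose ketone is unmasked from the methylene group of acrylate 16.

**Adjusting the cyclisation product (15 ⇒ 14 ⇒ 13 ⇒ 12).** Only protecting groups and the ester oxidation level change. C5–O receives a robust silyl group, C10–O a labile one, and the primary silyl ether at C8 from 10 stays the most easily removed.

**Key disconnection (12 ⇒ 11 ⇒ 10).** The two ring C–O bonds (O–C4, O–C1) and the C5–O and C10–O bonds are cut together, which returns the tetrahydrofuran diol 12 to the acyclic dienoate 10. This is the place to cut because one reagent then sets C1, C4 and C10 (and the sacrificial C5) from two alkene geometries and a single face choice, on an achiral chain.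

**Dienoate (10 ⇒ 9 ⇒ 8 ⇒ 7 ⇒ 6 + 4; 6 ⇐ 5).** The C4–methyl bond is cut at enol phosphate 9 (cuprate substitution fixes 2E). The C2–C3 bond is cut at keto ester 7 (alkylation of dianion 6 with allylic chloride 4).

**Z alkene (4 ⇒ 3 ⇒ 2 ⇒ 1).** The Z geometry of C1=C10, which decides C10, is taken from the ring of lactone 1. The two hydroxyls of diol 2 are told apart by allylic reactivity.

## Alternatives that were turned down

**Alternative 1:** ring expansion by anionic oxy-Cope rearrangement.
- Disconnection: the C8–C9 bond of the carbocycle, formed while the C1–C6 bond of a six-membered ring breaks.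
- Forward key step: the potassium alkoxide of a cyclohexanol bearing two adjacent alkenyl groups rearranges [3,3] to cyclodecenone A1, formed as its C6–C7 enolate, with an E C1=C10 alkene, the C8 oxygen and the C4 silyl ether.
- For: the ten-membered ring comes from a unimolecular, strain-releasing step without dilution, and the regiodefined enolate can take on C11. On ring formation this is stronger than the chosen route, whose step 16 is a high-dilution closure.
- Against: the tetrahydrofuran is still missing. It would need epoxidation of C1=C10 and transannular opening by O4, and the face of that epoxidation (C1 and C10 relative to C4) is left to the conformation of a medium ring. C4 and C8 must already be correct in the six-membered precursor. C5 arrives without oxygen.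
- Comparison: the chosen route sets C1, C4 and C10 in one step with relative configuration fixed by alkene geometry, six steps from an achiral chain; it pays with a macrocyclisation.

**Alternative 2:** oxyallyl–furan [4+3] cycloaddition, then Baeyer–Villiger cleavage.
- Disconnection: C4–C5 and C1–C10, both made across the α-carbons of 2-methylfuran A2, whose oxygen becomes the ether bridge.
- Forward key step: an oxyallyl cation from an α-chloro ketone adds to A2 to give oxabicycle A3. Baeyer–Villiger oxidation then inserts oxygen next to C10 (retention), giving the C10 hydroxyl and C6 as a carboxyl carbon.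
- For: two C–C bonds and the cis bridge in one step from two cheap components. On brevity to the tetrahydrofuran core it is stronger than the chosen route (seven steps to 12).
- Against: an unsymmetrical cation and an unsymmetrical furan leave regiochemistry and endo/exo selectivity (the C10 configuration) open. The adduct is racemic without an added auxiliary or resolution. C5 is a bare methylene.
- Comparison: the chosen route derives C10 from alkene geometry and the absolute configuration from a catalyst, with a separable-diastereomer auxiliary in reserve. Both routes then face the same carbocycle closure.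

**Alternative 3:** macrocyclisation by enol silane capture of a C4 oxocarbenium ion.
- Disconnection: C4–C5, closing the carbocycle and creating quaternary C4 at once.
- Forward key step: a silyl triflate ionises the cyclic methyl ketal at C4, and C5 of the tethered C6 silyl enol ether captures the ion, giving bridged ketone A4 with all butenolide carbons in place.
- For: it is the most convergent plan. The tether can reach C4 only from the face of the C1 side chain, so the cis bridge is enforced, and the C6 ketone is at the right level for enol-lactonisation to C5=C6. Its endgame is shorter than the chosen one.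
- Against: a quaternary centre and a strained ring are formed in one cationic step, in which proton loss from the oxocarbenium ion and oligomerisation are easier. The Lewis acid must spare a tert-butyl ester, an allylic acetate and a tertiary silyl ether. C1, C8 and C10 each need their own asymmetric step in a long acyclic precursor.
- Comparison: the chosen route makes C1, C4 and C10 in one operation and closes the ring at a secondary carbon under neutral chromium conditions.

Key step: step 7

## Remarks before the steps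

- Germacrane numbers C1–C13 are used for all intermediates. TBS = tert-butyldimethylsilyl, TBDPS = tert-butyldiphenylsilyl, TMS = trimethylsilyl.
- Assumption: the cinchonidinium salt selects the enoate face that leads to 4R; if the sense is the opposite, its cinchoninium pseudoenantiomer is used with nothing else changed.
- Assumption: compounds 1, 5, 16 and 30 are purchasable.

## Steps

Step 1
Reactants: 1 4-methyl-5,6-dihydro-2H-pyran-2-one
Product: 2 (2Z)-3-methylpent-2-ene-1,5-diol
Conditions: i-Bu2AlH (3 equiv), CH2Cl2, −78 → 0 °C; Rochelle salt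
Reagents that add atoms: none
Why: 1,2-reduction of the conjugated lactone opens the ring to the diol; the Z geometry is inherited from the ring and no stereocentre is formed.

Step 2
Reactants: 2 (2Z)-3-methylpent-2-ene-1,5-diol
Product: 3 (3Z)-5-chloro-3-methylpent-3-en-1-ol
Conditions: N-chlorosuccinimide (2.2 equiv), Me2S (2.5 equiv), CH2Cl2, −20 → 0 °C
Reagents that add atoms: N-chlorosuccinimide, ClN1C(=O)CCC1=O
Why: Corey–Kim halogenation: both hydroxyls form alkoxysulfonium salts, but only the allylic one is displaced by chloride (SN2 at the primary carbon, no transposition), and the saturated one returns the alcohol on work-up.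

Step 3
Reactants: 3 (3Z)-5-chloro-3-methylpent-3-en-1-ol
Product: 4 tert-butyl{[(3Z)-5-chloro-3-methylpent-3-en-1-yl]oxy}dimethylsilane
Conditions: TBSCl, imidazole, CH2Cl2, 0 °C
Reagents that add atoms: tert-butyldimethylsilyl chloride, CC(C)(C)[Si](C)(C)Cl
Why: Standard silylation of a primary alcohol, run cold and directly after step 2 so that the hydroxyl cannot close onto the allylic chloride.

Step 4
Reactants: 4 tert-butyl{[(3Z)-5-chloro-3-methylpent-3-en-1-yl]oxy}dimethylsilane; 5 methyl 3-oxobutanoate
Product: 7 methyl (6Z)-9-[(tert-butyldimethylsilyl)oxy]-7-methyl-3-oxonon-6-enoate, via methyl acetoacetate dianion 6 (not isolated)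
Conditions: 5, NaH, THF, 0 °C; n-BuLi, 0 °C; then 4, 0 °C → rt
Reagents that add atoms: none
Why: Weiler dianion alkylation: the terminal, more basic carbanion of 6 displaces the primary allylic chloride by SN2 and forms C2–C3 without touching the alkene geometry.

Step 5
Reactants: 7 methyl (6Z)-9-[(tert-butyldimethylsilyl)oxy]-7-methyl-3-oxonon-6-enoate
Product: 9 methyl (2Z,6Z)-9-[(tert-butyldimethylsilyl)oxy]-3-[(diethoxyphosphoryl)oxy]-7-methylnona-2,6-dienoate, via sodium enolate 8 (not isolated)
Conditions: NaH, Et2O, 0 °C; ClP(O)(OEt)2, 0 °C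
Reagents that add atoms: diethyl chlorophosphate, CCOP(=O)(Cl)OCC
Why: In ether the sodium enolate is chelated between the two carbonyl oxygens, so O-phosphorylation gives the Z enol phosphate.

Step 6
Reactants: 9 methyl (2Z,6Z)-9-[(tert-butyldimethylsilyl)oxy]-3-[(diethoxyphosphoryl)oxy]-7-methylnona-2,6-dienoate
Product: 10 methyl (2E,6Z)-9-[(tert-butyldimethylsilyl)oxy]-3,7-dimethylnona-2,6-dienoate
Conditions: CuI (3 equiv), MeLi (6 equiv), Et2O, 0 °C; then 9, −78 → −45 °C
Reagents that add atoms: methyllithium, C[Li] (delivered as lithium dimethylcuprate, [Li+].C[Cu-]C)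
Why: Addition–elimination of the Gilman cuprate on the β-phosphoryloxy enoate replaces phosphate by methyl with retention, which fixes the 2E geometry without an isomer separation.

Step 7
Reactants: 10 methyl (2E,6Z)-9-[(tert-butyldimethylsilyl)oxy]-3,7-dimethylnona-2,6-dienoate
Product: 12 methyl (2S)-2-hydroxy-2-[(2R,5S)-5-[(2R)-4-[(tert-butyldimethylsilyl)oxy]-2-hydroxybutan-2-yl]-2-methyloxolan-2-yl]acetate, via cyclic manganese diester 11 (not isolated)
Conditions: KMnO4 (powder, 1.6 equiv), AcOH (6 equiv), O-allyl-N-(9-anthracenylmethyl)cinchonidinium bromide (0.1 equiv), CH2Cl2, −30 °C; aq. Na2S2O5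
Reagents that add atoms: potassium permanganate, [K+].[O-][Mn](=O)(=O)=O
Why: Permanganate, carried into CH2Cl2 as an ion pair with the chiral ammonium cation, adds [3+2] to the electron-poor C4=C5 alkene and gives the cyclic diester 11 of pentavalent manganese. The C4-bound oxygen and an oxo ligand of 11 then add [3+2] across C1=C10 on the face where the metal sits, and hydrolysis releases the diol. The closest known reaction type is the permanganate oxidative cyclisation of 1,5-dienes and 2,6-dienoates to 2,5-cis-tetrahydrofuran diols, including its phase-transfer version with chiral ammonium salts. The tetrahydrofuran closes by 5-exo O–C1 bond formation within this second suprafacial cycloaddition, so the ring can only be 2,5-cis. C4 and C5 take their absolute configuration from the face of the enoate selected by the ion pair, and their relative (threo) configuration from syn addition to the 2E alkene. C1 follows from the cis ring, and C10 from syn addition to the 6Z alkene. The step needs site selectivity (enoate first, secured by the faster reaction of permanganate with the conjugated alkene), chemoselectivity against cleavage (low temperature, AcOH) and face selectivity (catalyst). The TBS ether is inert.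

Step 8
Reactants: 12 methyl (2S)-2-hydroxy-2-[(2R,5S)-5-[(2R)-4-[(tert-butyldimethylsilyl)oxy]-2-hydroxybutan-2-yl]-2-methyloxolan-2-yl]acetate
Product: 14 methyl (2S)-2-[(TBS)oxy]-2-[(2R,5S)-5-[(2R)-4-[(TBS)oxy]-2-[(TMS)oxy]butan-2-yl]-2-methyloxolan-2-yl]acetate, via C5 mono-TBS ether 13 (not isolated)
Conditions: TBSOTf (1.2 equiv), 2,6-lutidine, CH2Cl2, −78 → −40 °C; then TMSOTf (1.5 equiv), −40 → 0 °C
Reagents that add atoms: tert-butyldimethylsilyl triflate, CC(C)(C)[Si](C)(C)OS(=O)(=O)C(F)(F)F; trimethylsilyl triflate, C[Si](C)(C)OS(=O)(=O)C(F)(F)F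
Why: At low temperature the silyl triflate silylates the secondary C5 hydroxyl before the tertiary one; the tertiary C10 hydroxyl is then capped with the small, acid-labile TMS group so that it cannot quench the organomagnesium reagent of step 13.

Step 9
Reactants: 14 methyl (2S)-2-[(TBS)oxy]-2-[(2R,5S)-5-[(2R)-4-[(TBS)oxy]-2-[(TMS)oxy]butan-2-yl]-2-methyloxolan-2-yl]acetate
Product: 15 (2S)-2-[(TBS)oxy]-2-[(2R,5S)-5-[(2R)-4-[(TBS)oxy]-2-[(TMS)oxy]butan-2-yl]-2-methyloxolan-2-yl]acetaldehyde
Conditions: i-Bu2AlH (1.2 equiv), CH2Cl2, −78 °C; MeOH, Rochelle salt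
Reagents that add atoms: none
Why: Partial reduction of an α-silyloxy ester stops at the aldehyde, because the aluminium hemiacetal is stable at −78 °C until work-up.

Step 10
Reactants: 16 methyl 2-(hydroxymethyl)prop-2-enoate
Product: 17 methyl 2-{[(tert-butyldiphenylsilyl)oxy]methyl}prop-2-enoate
Conditions: TBDPSCl, imidazole, CH2Cl2, rt
Reagents that add atoms: tert-butyldiphenylsilyl chloride, CC(C)(C)[Si](Cl)(c1ccccc1)c1ccccc1
Why: Silylation of a primary alcohol; TBDPS is chosen because it survives the later acid removal of the primary TBS group and is a poor ligand for magnesium.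

Step 11
Reactants: 17 methyl 2-{[(tert-butyldiphenylsilyl)oxy]methyl}prop-2-enoate
Product: 19 methyl 3-[(tert-butyldiphenylsilyl)oxy]-2-oxopropanoate, via ozonide 18 (not isolated)
Conditions: O3, CH2Cl2, −78 °C; then Me2S, −78 °C → rt
Reagents that add atoms: ozone, [O-][O+]=O
Why: Ozonolysis of the 1,1-disubstituted alkene with reductive work-up gives the α-keto ester and formaldehyde.

Step 12
Reactants: 19 methyl 3-[(tert-butyldiphenylsilyl)oxy]-2-oxopropanoate
Product: 20 methyl 3,3-dibromo-2-{[(tert-butyldiphenylsilyl)oxy]methyl}prop-2-enoate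
Conditions: CBr4 (2 equiv), PPh3 (4 equiv), CH2Cl2, 0 °C
Reagents that add atoms: carbon tetrabromide, BrC(Br)(Br)Br
Why: Ramirez dibromo-olefination (the first stage of the Corey–Fuchs sequence) applies to the activated ketone carbonyl of an α-keto ester and forms C7=C11.

Step 13
Reactants: 15 (2S)-2-[(TBS)oxy]-2-[(2R,5S)-5-[(2R)-4-[(TBS)oxy]-2-[(TMS)oxy]butan-2-yl]-2-methyloxolan-2-yl]acetaldehyde; 20 methyl 3,3-dibromo-2-{[(tert-butyldiphenylsilyl)oxy]methyl}prop-2-enoate
Product: 23 (1S,4R,5R,6S,10R)-7-bromo-5,8-bis[(TBS)oxy]-13-[(TBDPS)oxy]-10-[(TMS)oxy]-1,4-epoxy-7,8-secogermacr-7(11)-en-6,12-olide, via magnesium carbenoid 21 (not isolated), via chloromagnesium alkoxide 22 (not isolated)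
Conditions: 20 (1.6 equiv), i-PrMgCl (1.5 equiv), THF, −78 °C; then 15, −78 → −20 °C; aq. NH4Cl
Reagents that add atoms: none
Why: Halogen–magnesium exchange on the 1,1-dibromoalkene takes the bromine cis to the ester, the less hindered one and the one whose carbenoid 21 is held by the ester carbonyl. Carbenoid 21 adds to the aldehyde (Felkin–Anh, anti to the C5 silyloxy group, giving 5,6-anti, 6S), and alkoxide 22, cis to the ester, lactonises. C5 and C6 are temporary centres that become trigonal in step 23.

Step 14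
Reactants: 23 (1S,4R,5R,6S,10R)-7-bromo-5,8-bis[(TBS)oxy]-13-[(TBDPS)oxy]-10-[(TMS)oxy]-1,4-epoxy-7,8-secogermacr-7(11)-en-6,12-olide
Product: 24 (1S,4R,5R,6S,10R)-7-bromo-5-[(TBS)oxy]-13-[(TBDPS)oxy]-8,10-dihydroxy-1,4-epoxy-7,8-secogermacr-7(11)-en-6,12-olide
Conditions: pyridinium p-toluenesulfonate (0.3 equiv), MeOH, rt
Reagents that add atoms: none
Why: Acid-catalysed methanolysis removes the primary TBS ether and the tertiary TMS ether; the hindered secondary TBS ether at C5 and the TBDPS ether are much slower.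

Step 15
Reactants: 24 (1S,4R,5R,6S,10R)-7-bromo-5-[(TBS)oxy]-13-[(TBDPS)oxy]-8,10-dihydroxy-1,4-epoxy-7,8-secogermacr-7(11)-en-6,12-olide
Product: 25 (1S,4R,5R,6S,10R)-7-bromo-5-[(TBS)oxy]-13-[(TBDPS)oxy]-10-hydroxy-8-oxo-1,4-epoxy-7,8-secogermacr-7(11)-en-6,12-olide
Conditions: 2,2,6,6-tetramethylpiperidin-1-oxyl (0.1 equiv), PhI(OAc)2 (1.2 equiv), CH2Cl2, rt
Reagents that add atoms: none
Why: Oxoammonium oxidation converts the primary alcohol to the aldehyde under near-neutral conditions; the tertiary alcohol is inert and the β-hydroxy aldehyde is not exposed to base.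

Step 16
Reactants: 25 (1S,4R,5R,6S,10R)-7-bromo-5-[(TBS)oxy]-13-[(TBDPS)oxy]-10-hydroxy-8-oxo-1,4-epoxy-7,8-secogermacr-7(11)-en-6,12-olide
Product: 26 (1S,4R,5R,6R,10R)-5-[(TBS)oxy]-13-[(TBDPS)oxy]-8,10-dihydroxy-1,4-epoxygermacr-7(11)-en-6,12-olide as a mixture of C8 epimers
Conditions: CrCl2 (10 equiv), NiCl2 (0.1 equiv), DMSO–THF, rt, 0.002 M, slow addition of 25
Reagents that add atoms: none
Why: Nozaki–Hiyama–Kishi reaction: zerovalent nickel inserts into the activated C7–Br bond, the alkenyl group passes to trivalent chromium and adds to the C8 aldehyde. The cis-tetrahydrofuran holds both arms on one face, the free hydroxyl is tolerated, and the C8 configuration is not relied on because step 17 erases it.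

Step 17
Reactants: 26 (1S,4R,5R,6R,10R)-5-[(TBS)oxy]-13-[(TBDPS)oxy]-8,10-dihydroxy-1,4-epoxygermacr-7(11)-en-6,12-olide as a mixture of C8 epimers
Product: 27 (1S,4R,5R,6R,10R)-5-[(TBS)oxy]-13-[(TBDPS)oxy]-10-hydroxy-8-oxo-1,4-epoxygermacr-7(11)-en-6,12-olide
Conditions: Dess–Martin periodinane, NaHCO3, CH2Cl2, 0 °C → rt
Reagents that add atoms: none
Why: Buffered Dess–Martin oxidation of the secondary allylic alcohol makes both C8 epimers converge on one ketone; the tertiary alcohol does not react.

Step 18
Reactants: 27 (1S,4R,5R,6R,10R)-5-[(TBS)oxy]-13-[(TBDPS)oxy]-10-hydroxy-8-oxo-1,4-epoxygermacr-7(11)-en-6,12-olide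
Product: 29 (1S,4R,5R,6R,8S,10R)-5-[(TBS)oxy]-13-[(TBDPS)oxy]-8,10-dihydroxy-1,4-epoxygermacr-7(11)-en-6,12-olide, via C10 diethylborinate 28 (not isolated)
Conditions: Et2BOMe (1.2 equiv), THF–MeOH (4:1), −78 °C; NaBH4 (1.5 equiv), −78 °C; AcOH, then MeOH co-evaporation
Reagents that add atoms: none
Why: Narasaka–Prasad reduction: boron ties the C10 oxygen and the C8 ketone into a six-membered chelate (28) with the larger C10 substituent (C1) equatorial, and external hydride attacks axially. This gives the 1,3-syn diol, that is 8S. At −78 °C the chelated ketone is the activated carbonyl, so 1,2-addition is favoured over attack on the butenolide.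

Step 19
Reactants: 30 methyl (2S)-2-methyloxirane-2-carboxylate
Product: 31 potassium (2S)-2-methyloxirane-2-carboxylate
Conditions: KOH (1.0 equiv), MeOH, 0 °C; evaporation, drying
Reagents that add atoms: potassium hydroxide, [K+].[OH-]
Why: Saponification with one equivalent of cold hydroxide is faster than epoxide opening, the α-carbon is quaternary and cannot epimerise, and isolating the salt avoids the acid-sensitive free epoxy acid.

Step 20
Reactants: 29 (1S,4R,5R,6R,8S,10R)-5-[(TBS)oxy]-13-[(TBDPS)oxy]-8,10-dihydroxy-1,4-epoxygermacr-7(11)-en-6,12-olide; 31 potassium (2S)-2-methyloxirane-2-carboxylate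
Product: 33 (1S,4R,5R,6R,8S,10R)-5-[(TBS)oxy]-13-[(TBDPS)oxy]-10-hydroxy-1,4-epoxygermacr-7(11)-en-6,12-olid-8-yl (2S)-2-methyloxirane-2-carboxylate, via mixed anhydride 32 (not isolated)
Conditions: 31 (3 equiv), 2,4,6-trichlorobenzoyl chloride, THF, rt; then 29, 4-(dimethylamino)pyridine, toluene, rt
Reagents that add atoms: none
Why: Yamaguchi esterification: the hindered mixed anhydride transfers the α-quaternary acyl group through its acylpyridinium to the secondary allylic C8 hydroxyl with retention at C8; the tertiary C10 hydroxyl is too hindered to compete.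

Step 21
Reactants: 33 (1S,4R,5R,6R,8S,10R)-5-[(TBS)oxy]-13-[(TBDPS)oxy]-10-hydroxy-1,4-epoxygermacr-7(11)-en-6,12-olid-8-yl (2S)-2-methyloxirane-2-carboxylate
Product: 34 (1S,4R,5R,6R,8S,10R)-5,10,13-trihydroxy-1,4-epoxygermacr-7(11)-en-6,12-olid-8-yl (2S)-2-methyloxirane-2-carboxylate
Conditions: HF·pyridine, pyridine, THF, 0 °C → rt
Reagents that add atoms: none
Why: Buffered hydrogen fluoride cleaves both silyl ethers by attack at silicon; an epoxide flanked by an ester is a poor substrate for acid opening and should survive the buffered medium.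

Step 22
Reactants: 34 (1S,4R,5R,6R,8S,10R)-5,10,13-trihydroxy-1,4-epoxygermacr-7(11)-en-6,12-olid-8-yl (2S)-2-methyloxirane-2-carboxylate
Product: 35 (1S,4R,5R,6R,8S,10R)-13-acetoxy-5,10-dihydroxy-1,4-epoxygermacr-7(11)-en-6,12-olid-8-yl (2S)-2-methyloxirane-2-carboxylate
Conditions: Ac2O (1.2 equiv), pyridine, CH2Cl2, 0 °C
Reagents that add atoms: acetic anhydride, CC(=O)OC(C)=O
Why: Without an acyl-transfer catalyst the primary allylic C13 hydroxyl is acetylated well before the neopentyl-type secondary C5 hydroxyl and the tertiary C10 hydroxyl.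

Step 23
Reactants: 35 (1S,4R,5R,6R,8S,10R)-13-acetoxy-5,10-dihydroxy-1,4-epoxygermacr-7(11)-en-6,12-olid-8-yl (2S)-2-methyloxirane-2-carboxylate
Product: 37 (1S,4R,5E,8S,10R)-13-acetoxy-10-hydroxy-1,4-epoxygermacra-5,7(11)-dien-6,12-olid-8-yl (2S)-2-methyloxirane-2-carboxylate, via C5 mesylate 36 (not isolated)
Conditions: MsCl (1.5 equiv), Et3N (3 equiv), CH2Cl2, −20 °C; then DBU (2 equiv), −20 → 0 °C
Reagents that add atoms: none
Why: Mesylation of the secondary C5 hydroxyl, then E1cB elimination: DBU removes the vinylogously acidic C6–H of the butenolide and the dienolate expels mesylate to give the conjugated ylidene butenolide. The bridged ring allows only the geometry with C4 and C7 cis (5E), and C1, C4, C8 and C10 are untouched.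

## Compound list

1 | 4-methyl-5,6-dihydro-2H-pyran-2-one | CC1=CC(=O)OCC1 | starting material
2 | (2Z)-3-methylpent-2-ene-1,5-diol | OC/C=C(/C)CCO | intermediate
3 | (3Z)-5-chloro-3-methylpent-3-en-1-ol | ClC/C=C(/C)CCO | intermediate
4 | tert-butyl{[(3Z)-5-chloro-3-methylpent-3-en-1-yl]oxy}dimethylsilane | ClC/C=C(/C)CCO[Si](C)(C)C(C)(C)C | intermediate
5 | methyl 3-oxobutanoate (methyl acetoacetate) | COC(=O)CC(C)=O | starting material
6 | methyl acetoacetate dianion, sodium lithium salt | [CH2-]C(=O)[CH-]C(=O)OC.[Na+].[Li+] | intermediate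
7 | methyl (6Z)-9-[(tert-butyldimethylsilyl)oxy]-7-methyl-3-oxonon-6-enoate | COC(=O)CC(=O)CC/C=C(/C)CCO[Si](C)(C)C(C)(C)C | intermediate
8 | sodium (Z)-enolate of 7 | COC(=O)/C=C(\[O-])CC/C=C(/C)CCO[Si](C)(C)C(C)(C)C.[Na+] | intermediate
9 | methyl (2Z,6Z)-9-[(tert-butyldimethylsilyl)oxy]-3-[(diethoxyphosphoryl)oxy]-7-methylnona-2,6-dienoate | COC(=O)/C=C(\OP(=O)(OCC)OCC)CC/C=C(/C)CCO[Si](C)(C)C(C)(C)C | intermediate
10 | methyl (2E,6Z)-9-[(tert-butyldimethylsilyl)oxy]-3,7-dimethylnona-2,6-dienoate | COC(=O)/C=C(\C)CC/C=C(/C)CCO[Si](C)(C)C(C)(C)C | intermediate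
11 | potassium salt of the cyclic manganate diester across C4=C5 of 10 (pentavalent manganese; C4 R, C5 S) | COC(=O)[C@H]1O[Mn](=O)([O-])O[C@]1(C)CC/C=C(/C)CCO[Si](C)(C)C(C)(C)C.[K+] | intermediate
12 | methyl (2S)-2-hydroxy-2-[(2R,5S)-5-[(2R)-4-[(tert-butyldimethylsilyl)oxy]-2-hydroxybutan-2-yl]-2-methyloxolan-2-yl]acetate (C1 S, C4 R, C5 S, C10 R) | COC(=O)[C@@H](O)[C@@]1(C)CC[C@H](O1)[C@](C)(O)CCO[Si](C)(C)C(C)(C)C | intermediate
13 | methyl (2S)-2-[(tert-butyldimethylsilyl)oxy]-2-[(2R,5S)-5-[(2R)-4-[(tert-butyldimethylsilyl)oxy]-2-hydroxybutan-2-yl]-2-methyloxolan-2-yl]acetate | COC(=O)[C@@H](O[Si](C)(C)C(C)(C)C)[C@@]1(C)CC[C@H](O1)[C@](C)(O)CCO[Si](C)(C)C(C)(C)C | intermediate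
14 | methyl (2S)-2-[(tert-butyldimethylsilyl)oxy]-2-[(2R,5S)-5-[(2R)-4-[(tert-butyldimethylsilyl)oxy]-2-[(trimethylsilyl)oxy]butan-2-yl]-2-methyloxolan-2-yl]acetate | COC(=O)[C@@H](O[Si](C)(C)C(C)(C)C)[C@@]1(C)CC[C@H](O1)[C@](C)(O[Si](C)(C)C)CCO[Si](C)(C)C(C)(C)C | intermediate
15 | (2S)-2-[(tert-butyldimethylsilyl)oxy]-2-[(2R,5S)-5-[(2R)-4-[(tert-butyldimethylsilyl)oxy]-2-[(trimethylsilyl)oxy]butan-2-yl]-2-methyloxolan-2-yl]acetaldehyde | O=C[C@@H](O[Si](C)(C)C(C)(C)C)[C@@]1(C)CC[C@H](O1)[C@](C)(O[Si](C)(C)C)CCO[Si](C)(C)C(C)(C)C | intermediate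
16 | methyl 2-(hydroxymethyl)prop-2-enoate | COC(=O)C(=C)CO | starting material
17 | methyl 2-{[(tert-butyldiphenylsilyl)oxy]methyl}prop-2-enoate | COC(=O)C(=C)CO[Si](c1ccccc1)(c1ccccc1)C(C)(C)C | intermediate
18 | methyl 3-{[(tert-butyldiphenylsilyl)oxy]methyl}-1,2,4-trioxolane-3-carboxylate (ozonide, racemic) | COC(=O)C1(CO[Si](c2ccccc2)(c2ccccc2)C(C)(C)C)OCOO1 | intermediate
19 | methyl 3-[(tert-butyldiphenylsilyl)oxy]-2-oxopropanoate | COC(=O)C(=O)CO[Si](c1ccccc1)(c1ccccc1)C(C)(C)C | intermediate
20 | methyl 3,3-dibromo-2-{[(tert-butyldiphenylsilyl)oxy]methyl}prop-2-enoate | COC(=O)C(CO[Si](c1ccccc1)(c1ccccc1)C(C)(C)C)=C(Br)Br | intermediate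
21 | methyl (2E)-3-bromo-3-(chloromagnesio)-2-{[(tert-butyldiphenylsilyl)oxy]methyl}prop-2-enoate (magnesium cis to the ester) | COC(=O)/C(CO[Si](c1ccccc1)(c1ccccc1)C(C)(C)C)=C(/Br)[Mg]Cl | intermediate
22 | chloromagnesium C6 alkoxide of the open-chain adduct of 21 and 15 (C6 cis to the methyl ester across C7=C11; 1S,4R,5R,6S,10R) | COC(=O)/C(CO[Si](c1ccccc1)(c1ccccc1)C(C)(C)C)=C(/Br)[C@@H](O[Mg]Cl)[C@@H](O[Si](C)(C)C(C)(C)C)[C@@]2(C)CC[C@H](O2)[C@](C)(O[Si](C)(C)C)CCO[Si](C)(C)C(C)(C)C | intermediate
23 | (1S,4R,5R,6S,10R)-7-bromo-5,8-bis[(tert-butyldimethylsilyl)oxy]-13-[(tert-butyldiphenylsilyl)oxy]-10-[(trimethylsilyl)oxy]-1,4-epoxy-7,8-secogermacr-7(11)-en-6,12-olide | BrC1=C(CO[Si](c2ccccc2)(c2ccccc2)C(C)(C)C)C(=O)O[C@H]1[C@@H](O[Si](C)(C)C(C)(C)C)[C@@]3(C)CC[C@H](O3)[C@](C)(O[Si](C)(C)C)CCO[Si](C)(C)C(C)(C)C | intermediate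
24 | (1S,4R,5R,6S,10R)-7-bromo-5-[(tert-butyldimethylsilyl)oxy]-13-[(tert-butyldiphenylsilyl)oxy]-8,10-dihydroxy-1,4-epoxy-7,8-secogermacr-7(11)-en-6,12-olide | BrC1=C(CO[Si](c2ccccc2)(c2ccccc2)C(C)(C)C)C(=O)O[C@H]1[C@@H](O[Si](C)(C)C(C)(C)C)[C@@]3(C)CC[C@H](O3)[C@](C)(O)CCO | intermediate
25 | (1S,4R,5R,6S,10R)-7-bromo-5-[(tert-butyldimethylsilyl)oxy]-13-[(tert-butyldiphenylsilyl)oxy]-10-hydroxy-8-oxo-1,4-epoxy-7,8-secogermacr-7(11)-en-6,12-olide (C8 aldehyde) | BrC1=C(CO[Si](c2ccccc2)(c2ccccc2)C(C)(C)C)C(=O)O[C@H]1[C@@H](O[Si](C)(C)C(C)(C)C)[C@@]3(C)CC[C@H](O3)[C@](C)(O)CC=O | intermediate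
26 | (1S,4R,5R,6R,10R)-5-[(tert-butyldimethylsilyl)oxy]-13-[(tert-butyldiphenylsilyl)oxy]-8,10-dihydroxy-1,4-epoxygermacr-7(11)-en-6,12-olide, mixture of C8 epimers | CC(C)(C)[Si](c4ccccc4)(c4ccccc4)OCC1=C2[C@H]([C@@H](O[Si](C)(C)C(C)(C)C)[C@@]3(C)CC[C@H](O3)[C@](C)(O)CC2O)OC1=O | intermediate
27 | (1S,4R,5R,6R,10R)-5-[(tert-butyldimethylsilyl)oxy]-13-[(tert-butyldiphenylsilyl)oxy]-10-hydroxy-8-oxo-1,4-epoxygermacr-7(11)-en-6,12-olide | CC(C)(C)[Si](c4ccccc4)(c4ccccc4)OCC1=C2[C@H]([C@@H](O[Si](C)(C)C(C)(C)C)[C@@]3(C)CC[C@H](O3)[C@](C)(O)CC2=O)OC1=O | intermediate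
28 | C10 O-diethylborinate of 27 (drawn without the boron–ketone coordination) | CC(C)(C)[Si](c4ccccc4)(c4ccccc4)OCC1=C2[C@H]([C@@H](O[Si](C)(C)C(C)(C)C)[C@@]3(C)CC[C@H](O3)[C@](C)(OB(CC)CC)CC2=O)OC1=O | intermediate
29 | (1S,4R,5R,6R,8S,10R)-5-[(tert-butyldimethylsilyl)oxy]-13-[(tert-butyldiphenylsilyl)oxy]-8,10-dihydroxy-1,4-epoxygermacr-7(11)-en-6,12-olide | CC(C)(C)[Si](c4ccccc4)(c4ccccc4)OCC1=C2[C@H]([C@@H](O[Si](C)(C)C(C)(C)C)[C@@]3(C)CC[C@H](O3)[C@](C)(O)C[C@@H]2O)OC1=O | intermediate
30 | methyl (2S)-2-methyloxirane-2-carboxylate | COC(=O)[C@]1(C)CO1 | starting material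
31 | potassium (2S)-2-methyloxirane-2-carboxylate | [K+].[O-]C(=O)[C@]1(C)CO1 | intermediate
32 | (2S)-2-methyloxirane-2-carboxylic 2,4,6-trichlorobenzoic anhydride | O=C(OC(=O)[C@]1(C)CO1)c2c(Cl)cc(Cl)cc2Cl | intermediate
33 | (1S,4R,5R,6R,8S,10R)-5-[(tert-butyldimethylsilyl)oxy]-13-[(tert-butyldiphenylsilyl)oxy]-10-hydroxy-1,4-epoxygermacr-7(11)-en-6,12-olid-8-yl (2S)-2-methyloxirane-2-carboxylate | CC(C)(C)[Si](c4ccccc4)(c4ccccc4)OCC1=C2[C@H]([C@@H](O[Si](C)(C)C(C)(C)C)[C@@]3(C)CC[C@H](O3)[C@](C)(O)C[C@@H]2OC(=O)[C@]5(C)CO5)OC1=O | intermediate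
34 | (1S,4R,5R,6R,8S,10R)-5,10,13-trihydroxy-1,4-epoxygermacr-7(11)-en-6,12-olid-8-yl (2S)-2-methyloxirane-2-carboxylate | OCC1=C2[C@H]([C@@H](O)[C@@]3(C)CC[C@H](O3)[C@](C)(O)C[C@@H]2OC(=O)[C@]5(C)CO5)OC1=O | intermediate
35 | (1S,4R,5R,6R,8S,10R)-13-acetoxy-5,10-dihydroxy-1,4-epoxygermacr-7(11)-en-6,12-olid-8-yl (2S)-2-methyloxirane-2-carboxylate | CC(=O)OCC1=C2[C@H]([C@@H](O)[C@@]3(C)CC[C@H](O3)[C@](C)(O)C[C@@H]2OC(=O)[C@]5(C)CO5)OC1=O | intermediate
36 | (1S,4R,5R,6R,8S,10R)-13-acetoxy-10-hydroxy-5-[(methylsulfonyl)oxy]-1,4-epoxygermacr-7(11)-en-6,12-olid-8-yl (2S)-2-methyloxirane-2-carboxylate | CC(=O)OCC1=C2[C@H]([C@@H](OS(C)(=O)=O)[C@@]3(C)CC[C@H](O3)[C@](C)(O)C[C@@H]2OC(=O)[C@]5(C)CO5)OC1=O | intermediate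
37 | CNP0142137.1: (1S,4R,5E,8S,10R)-13-acetoxy-10-hydroxy-1,4-epoxygermacra-5,7(11)-dien-6,12-olid-8-yl (2S)-2-methyloxirane-2-carboxylate | CC(=O)OCC1=C2/C(=C\[C@@]3(C)CC[C@H](O3)[C@](C)(O)C[C@@H]2OC(=O)[C@]2(C)CO2)OC1=O | target

## Step count and least certain steps

Total: 23 steps. Longest linear sequence: 19 steps from lactone 1 (steps 1–9, 13–18, 20–23); steps 10–12 and step 19 are side branches.

**Step 7 (key step).** The most likely failure is insufficient discrimination between the two enoate faces. A methyl ester binds the chiral ammonium–permanganate ion pair less tightly than the aryl ketones for which this catalysis works best, so the diol could form with low enantiomeric purity. Over-oxidation of the C5 carbinol or cleavage of the diester would lower the material balance. Relative configuration is not at risk.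
- Fallback, from dienoate 10: saponification (LiOH, THF–MeOH–H2O) gives (2E,6Z)-9-[(tert-butyldimethylsilyl)oxy]-3,7-dimethylnona-2,6-dienoic acid F1.
- Its pivaloyl mixed anhydride acylates the sodium salt of bornane-10,2-sultam to give the N-dienoyl sultam F2.
- KMnO4/AcOH in acetone–water at −30 °C then gives the sultam tetrahydrofuran diol F3. The face is now chosen by a covalently bound auxiliary and the minor diastereomer can be removed by chromatography.
- Mg(OMe)2 in methanol releases the auxiliary and returns the route to methyl ester 12. The sultam antipode is chosen to match the required face.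

**Step 16.** Closure of the bridged ten-membered ring may be slower than intermolecular coupling or reduction of the C–Br bond. The alkenylchromium intermediate, which has the lactone oxygen on the neighbouring carbon, could also fragment by β-elimination to an allenic carboxylate.
- Fallback, from aldehyde 25: an acylative palladium closure with no polar carbon–metal bond at C7. Pinnick oxidation (NaClO2, NaH2PO4, 2-methylbut-2-ene) gives the C8 carboxylic acid F4.
- Ethanethiol with a carbodiimide gives the S-ethyl thioester F5.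
- Pd(PPh3)4 with hexamethylditin exchanges bromine for tin to give the C7 trimethylstannane F6.
- Intramolecular Liebeskind–Srogl coupling (Pd2(dba)3, tri(2-furyl)phosphine, copper thiophene-2-carboxylate Cu(O2CC4H3S), high dilution) forms C7–C8 at the ketone level and rejoins the route at ketone 27.

**Step 13.** The carbenoid may decompose (loss of magnesium halide) before it adds to the hindered α-silyloxy aldehyde, or the exchange may be incompletely selective between the two bromines.
- Fallback, from 15 and 20: Nozaki–Hiyama–Kishi coupling (CrCl2, catalytic NiCl2, DMSO, rt). It avoids a thermally fragile carbenoid; only the adduct formed at the bromine cis to the ester can lactonise, so it is separable from its isomer. The fallback arrives at the same bromobutenolide 23 without new intermediates.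

**Step 18.** The conformation of the ten-membered ring may override the boron chelate and deliver hydride to the other face (the 8R alcohol), or hydride may add in a conjugate sense to the ene-dicarbonyl system.
- Fallback, from ketone 27: if the (8R)-alcohol F7 is what forms, it is not discarded. (2S)-2-Methyloxirane-2-carboxylic acid F8 is freed from salt 31 by cold acidification. Mitsunobu esterification of F7 with F8 (PPh3, diisopropyl azodicarboxylate) inverts C8 and rejoins the route at ester 33.

**Step 23.** The dienolate formed by DBU may expel the C13 acetate instead of the C5 mesylate, or excess base may remove the C8 proton and trigger loss of acetate, giving cross-conjugated methylene lactones.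
- Fallback, from triol 34: the elimination is run with a non-leaving group on C13. Selective silylation of the primary hydroxyl (TBSCl, imidazole) gives the C13 TBS ether F9.
- MsCl/Et3N gives its C5 mesylate F10, and DBU gives the ylidene butenolide with C13–OTBS F11.
- Buffered HF·pyridine gives the C13 alcohol F12, and acetylation (Ac2O, pyridine) rejoins the route at target 37.

## Further compounds

F1 | step 7 | (2E,6Z)-9-[(tert-butyldimethylsilyl)oxy]-3,7-dimethylnona-2,6-dienoic acid | OC(=O)/C=C(\C)CC/C=C(/C)CCO[Si](C)(C)C(C)(C)C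
F2 | step 7 | N-[(2E,6Z)-9-[(tert-butyldimethylsilyl)oxy]-3,7-dimethylnona-2,6-dienoyl]bornane-10,2-sultam (one enantiomer; sultam drawn without its configuration here and in F3) | CC1(C)C2CCC13CS(=O)(=O)N(C3C2)C(=O)/C=C(\C)CC/C=C(/C)CCO[Si](C)(C)C(C)(C)C
F3 | step 7 | N-acylbornane-10,2-sultam analogue of diol 12 (C1 S, C4 R, C5 S, C10 R) | CC1(C)C2CCC13CS(=O)(=O)N(C3C2)C(=O)[C@@H](O)[C@@]4(C)CC[C@H](O4)[C@](C)(O)CCO[Si](C)(C)C(C)(C)C
F0 | step 13 | none | none
F4 | step 16 | (1S,4R,5R,6S,10R)-7-bromo-5-[(tert-butyldimethylsilyl)oxy]-13-[(tert-butyldiphenylsilyl)oxy]-10-hydroxy-1,4-epoxy-7,8-secogermacr-7(11)-en-6,12-olid-8-oic acid | BrC1=C(CO[Si](c2ccccc2)(c2ccccc2)C(C)(C)C)C(=O)O[C@H]1[C@@H](O[Si](C)(C)C(C)(C)C)[C@@]3(C)CC[C@H](O3)[C@](C)(O)CC(=O)O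
F5 | step 16 | S-ethyl thioester of F4 | BrC1=C(CO[Si](c2ccccc2)(c2ccccc2)C(C)(C)C)C(=O)O[C@H]1[C@@H](O[Si](C)(C)C(C)(C)C)[C@@]3(C)CC[C@H](O3)[C@](C)(O)CC(=O)SCC
F6 | step 16 | C7 trimethylstannyl analogue of F5 | C[Sn](C)(C)C1=C(CO[Si](c2ccccc2)(c2ccccc2)C(C)(C)C)C(=O)O[C@H]1[C@@H](O[Si](C)(C)C(C)(C)C)[C@@]3(C)CC[C@H](O3)[C@](C)(O)CC(=O)SCC
F7 | step 18 | (1S,4R,5R,6R,8R,10R)-5-[(tert-butyldimethylsilyl)oxy]-13-[(tert-butyldiphenylsilyl)oxy]-8,10-dihydroxy-1,4-epoxygermacr-7(11)-en-6,12-olide (C8 epimer of 29) | CC(C)(C)[Si](c4ccccc4)(c4ccccc4)OCC1=C2[C@H]([C@@H](O[Si](C)(C)C(C)(C)C)[C@@]3(C)CC[C@H](O3)[C@](C)(O)C[C@H]2O)OC1=O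
F8 | step 18 | (2S)-2-methyloxirane-2-carboxylic acid | OC(=O)[C@]1(C)CO1
F9 | step 23 | (1S,4R,5R,6R,8S,10R)-13-[(tert-butyldimethylsilyl)oxy]-5,10-dihydroxy-1,4-epoxygermacr-7(11)-en-6,12-olid-8-yl (2S)-2-methyloxirane-2-carboxylate | CC(C)(C)[Si](C)(C)OCC1=C2[C@H]([C@@H](O)[C@@]3(C)CC[C@H](O3)[C@](C)(O)C[C@@H]2OC(=O)[C@]5(C)CO5)OC1=O
F10 | step 23 | C5 mesylate of F9 | CC(C)(C)[Si](C)(C)OCC1=C2[C@H]([C@@H](OS(C)(=O)=O)[C@@]3(C)CC[C@H](O3)[C@](C)(O)C[C@@H]2OC(=O)[C@]5(C)CO5)OC1=O
F11 | step 23 | (1S,4R,5E,8S,10R)-13-[(tert-butyldimethylsilyl)oxy]-10-hydroxy-1,4-epoxygermacra-5,7(11)-dien-6,12-olid-8-yl (2S)-2-methyloxirane-2-carboxylate | CC(C)(C)[Si](C)(C)OCC1=C2/C(=C\[C@@]3(C)CC[C@H](O3)[C@](C)(O)C[C@@H]2OC(=O)[C@]5(C)CO5)OC1=O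
F12 | step 23 | (1S,4R,5E,8S,10R)-10,13-dihydroxy-1,4-epoxygermacra-5,7(11)-dien-6,12-olid-8-yl (2S)-2-methyloxirane-2-carboxylate | OCC1=C2/C(=C\[C@@]3(C)CC[C@H](O3)[C@](C)(O)C[C@@H]2OC(=O)[C@]5(C)CO5)OC1=O
A1 | alternative 1 | (E)-3-(4-methoxybenzyloxy)-5,9-dimethyl-9-(triethylsilyloxy)cyclodec-5-en-1-one | O=C1C[C@@H](OCc2ccc(OC)cc2)C/C(C)=C/CC[C@@](C)(O[Si](CC)(CC)CC)C1
A2 | alternative 2 | 2-methylfuran | Cc1ccco1
A3 | alternative 2 | 4-[2-(benzyloxy)ethyl]-1,4-dimethyl-8-oxabicyclo[3.2.1]oct-6-en-3-one | O=C1C[C@@]2(C)C=C[C@H](O2)[C@@]1(C)CCOCc1ccccc1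
A4 | alternative 3 | oxygen-bridged ten-membered C6 ketone with exocyclic C7=C11 tert-butyl enoate, C13 acetate, C8 TBS ether and C10 triethylsilyl ether | CC(=O)OC/C(C(=O)OC(C)(C)C)=C1/C(=O)C[C@@]2(C)CC[C@H](O2)[C@](C)(O[Si](CC)(CC)CC)C[C@@H]1O[Si](C)(C)C(C)(C)C
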